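**Plan**

- Numbering: pyranone ring O1–C6; side chain C1' (ketone carbon on C3) to C12' (ethyl terminus). The retrosynthesis cuts C3–C1' (C-acylation of the pyranedione), C7'–C8' (Suzuki–Miyaura coupling), C6'=C7' (boron Takai–Utimoto olefination), C8'=C9' (bromo-Wittig reaction), and O1–C2 and C3–C4 of the pyranone (lactonisation, Claisen condensation).
- Enabling feature: C1'–C6' with the methyl group on C4' is a 4-methylhexane chain oxidised at both ends (acyl C1', olefinic C6'). Its seven carbons are those of 4-methylcyclohexanone with the ring bond C1–C2 broken, so the ketone is cut by an enantioselective Baeyer–Villiger oxidation to the seven-membered lactone (R)-5-methyloxepan-2-one.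
- Forward order: the oxepanone is formed first, opened, oxidised to the C6' aldehyde and converted to the E-alkenylboronate. This is coupled with the Z-bromoenoate made from (S)-2-methylbutan-1-ol, and the methyl ester is hydrolysed. The dihydropyranedione ring is built separately, acylated at C3 with the chain acid, and the tert-butyl ester is removed last.
- Stereochemistry: C4' (R) comes from catalyst control in the Baeyer–Villiger step, C10' (S) from (S)-2-methylbutan-1-ol, and C6 (R) from methyl (R)-3-hydroxybutanoate. The 6'E bond comes from the Takai–Utimoto step; the 8'E bond from a Z-selective bromo-Wittig reaction followed by a stereoretentive coupling.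

Key step: step 1

Assumption: the sense of induction of the scandium catalyst with a 4-methyl group is taken to parallel that with other 4-substituted cyclohexanones; the ligand enantiomer is chosen to give the (R)-lactone, and the configuration of 3 is to be checked by optical rotation before it is carried on.

**Route**

Step 1
Reactants: 1 4-methylcyclohexanone
Product: 3 (R)-5-methyloxepan-2-one, via Criegee adduct 2 (not isolated)
Conditions: Sc(OTf)3 (5 mol %), C2-symmetric chiral N,N'-dioxide bis(2,6-diisopropylanilide) ligand (5 mol %), mCPBA (1.1 equiv), EtOAc, −20 °C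
Reagents that add atoms: 3-chloroperoxybenzoic acid (mCPBA), O=C(OO)c1cccc(Cl)c1
Why: mCPBA adds to the scandium-activated carbonyl group to give Criegee adduct 2, and a 1,2-shift of one α-methylene group from carbon to the proximal peroxide oxygen, with loss of 3-chlorobenzoate, inserts oxygen into that C1–C2 bond (Baeyer–Villiger oxidation; the closest known reaction type is the catalytic enantioselective desymmetrisation of 4-substituted cyclohexanones with chiral N,N'-dioxide–Sc(OTf)3 complexes and a peracid). The oxepanone ring is not closed by a cyclisation; it arises by ring expansion, the six-membered carbocycle taking up one oxygen atom in the migration step. The new stereocentre (C5 of 3, the prochiral C4 of 1) is set by the chiral scandium complex, which should hold the Criegee adduct so that only one of the two enantiotopic ring C–C bonds lies antiperiplanar to the O–O bond. The step needs enantiotopic-group selection only, since both α-carbons are methylene groups of equal migratory aptitude. The equatorial methyl group locks the chair and so presents the catalyst with one rigid conformer to discriminate, and no other oxidisable group is present.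

Step 2
Reactants: 3 (R)-5-methyloxepan-2-one
Product: 4 methyl (R)-6-hydroxy-4-methylhexanoate
Conditions: K2CO3 (0.1 equiv), MeOH, 0 °C to rt
Reagents that add atoms: methanol, CO
Why: Base-catalysed transesterification (lactone methanolysis) in a large excess of methanol should open the seven-membered lactone at the acyl–oxygen bond and leave the remote stereocentre untouched, the base being neutralised before concentration so that the hydroxy ester does not re-close.

Step 3
Reactants: 4 methyl (R)-6-hydroxy-4-methylhexanoate
Product: 5 methyl (R)-4-methyl-6-oxohexanoate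
Conditions: TEMPO (10 mol %), PhI(OAc)2 (1.1 equiv), CH2Cl2, rt
Reagents that add atoms: none
Why: Oxoammonium-mediated oxidation (TEMPO with PhI(OAc)2 as terminal oxidant) should stop at the aldehyde under anhydrous, near-neutral conditions that touch neither the methyl ester nor the stereocentre, which is not α to a carbonyl group.

Step 4
Reactants: 5 methyl (R)-4-methyl-6-oxohexanoate; 6 2-(dichloromethyl)-4,4,5,5-tetramethyl-1,3,2-dioxaborolane
Product: 8 methyl (4R,6E)-4-methyl-7-(4,4,5,5-tetramethyl-1,3,2-dioxaborolan-2-yl)hept-6-enoate, via gem-dichromium reagent 7 (not isolated)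
Conditions: CrCl2 (8 equiv), LiI (4 equiv), 6 (2 equiv), THF, rt
Reagents that add atoms: none
Why: Takai–Utimoto olefination in its boron variant: CrCl2 (divalent chromium) reduces both C–Cl bonds of 6 to the geminal dichromium reagent 7, which adds to the aldehyde and eliminates with boron and the alkyl chain trans, so the E-alkenylboronate should form while the methyl ester, inert to organochromium reagents, survives.

Step 5
Reactants: 9 (S)-2-methylbutan-1-ol
Product: 10 (S)-2-methylbutanal
Conditions: TEMPO (1 mol %), KBr (10 mol %), aq. NaOCl (1.1 equiv, buffered with NaHCO3), CH2Cl2/H2O, 0 °C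
Reagents that add atoms: none
Why: Anelli oxidation (TEMPO-catalysed hypochlorite oxidation) is fast, biphasic and buffered near neutrality, so the aldehyde should form without over-oxidation and without enolisation of its α-stereocentre; it is used at once as a dried CH2Cl2 solution.

Step 6
Reactants: 10 (S)-2-methylbutanal; 11 tert-butyl (triphenylphosphoranylidene)acetate
Product: 13 tert-butyl (2Z,4S)-2-bromo-4-methylhex-2-enoate, via bromo ylide 12 (not isolated)
Conditions: 11 (1.2 equiv), NBS (1.2 equiv), CH2Cl2, −20 °C; then 10, K2CO3 (solid), −20 °C to rt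
Reagents that add atoms: N-bromosuccinimide, O=C1CCC(=O)N1Br
Why: Halogenation–Wittig sequence: the stabilised ylide 11 is brominated at carbon and deprotonated to bromo ylide 12, which should olefinate the aldehyde under non-enolising conditions with the ester trans to the sec-butyl group, as stabilised ylides do, giving the 2Z-bromoalkene (minor 2E isomer removed by chromatography) with C4 unchanged.

Step 7
Reactants: 8 methyl (4R,6E)-4-methyl-7-(4,4,5,5-tetramethyl-1,3,2-dioxaborolan-2-yl)hept-6-enoate; 13 tert-butyl (2Z,4S)-2-bromo-4-methylhex-2-enoate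
Product: 14 methyl (4R,6E,8E,10S)-8-(tert-butoxycarbonyl)-4,10-dimethyldodeca-6,8-dienoate
Conditions: PdCl2(dppf) (5 mol %; dppf = 1,1'-bis(diphenylphosphino)ferrocene), K3PO4 (3 equiv), THF/H2O, 45 °C
Reagents that add atoms: none
Why: Suzuki–Miyaura coupling: oxidative addition into the activated C–Br bond of the α-bromo enoate, transmetalation from the alkenylboronate and reductive elimination all proceed with retention, so the 6E,8E-diene should result (the 2Z bromide becomes the 8E alkene only because carbon replaces bromine in the priority order) and neither sp3 stereocentre is involved.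

Step 8
Reactants: 14 methyl (4R,6E,8E,10S)-8-(tert-butoxycarbonyl)-4,10-dimethyldodeca-6,8-dienoate
Product: 15 (4R,6E,8E,10S)-8-(tert-butoxycarbonyl)-4,10-dimethyldodeca-6,8-dienoic acid
Conditions: LiOH·H2O (2 equiv), THF/H2O (3:1), 0 °C to rt; then cold 1 M HCl to pH 4
Reagents that add atoms: lithium hydroxide, [Li+].[OH-]
Why: Saponification should cleave only the unhindered methyl ester, since hydroxide attack on the conjugated, α-branched tert-butyl ester is sterically blocked, and the brief cold acidification leaves that ester and the diene intact.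

Step 9
Reactants: 16 methyl (R)-3-hydroxybutanoate; 17 tert-butyl acetate
Product: 19 tert-butyl (R)-5-hydroxy-3-oxohexanoate, via lithium enolate 18 (not isolated)
Conditions: LiN(iPr)2 (3.6 equiv), 17 (3.6 equiv), THF, −78 °C; then 16, −78 to −30 °C; AcOH quench
Reagents that add atoms: none
Why: Crossed Claisen condensation: an excess of lithium enolate 18 is used because one equivalent is spent on the hydroxyl group and one on the acidic β-keto ester formed, and at low temperature the lithium alkoxide of 16 should undergo neither retro-aldol cleavage nor elimination, so the carbinol centre keeps its R configuration.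

Step 10
Reactants: 19 tert-butyl (R)-5-hydroxy-3-oxohexanoate
Product: 21 (R)-6-methyldihydro-2H-pyran-2,4(3H)-dione, via hydroxy keto acid 20 (not isolated)
Conditions: CF3CO2H, CH2Cl2, 0 °C to rt
Reagents that add atoms: none
Why: Acidolysis of the tert-butyl ester gives hydroxy keto acid 20, whose 6-exo-trig lactonisation in CF3CO2H should outrun decarboxylation at room temperature, and since the C–O bond at the stereocentre is not broken C6 stays R.

Step 11
Reactants: 15 (4R,6E,8E,10S)-8-(tert-butoxycarbonyl)-4,10-dimethyldodeca-6,8-dienoic acid; 21 (R)-6-methyldihydro-2H-pyran-2,4(3H)-dione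
Product: 23 tert-butyl (2E,4S)-2-[(1E,4R)-7-[(6R)-4-hydroxy-6-methyl-2-oxo-5,6-dihydro-2H-pyran-3-yl]-4-methyl-7-oxohept-1-en-1-yl]-4-methylhex-2-enoate, via enol ester 22 (not isolated)
Conditions: DCC (1.1 equiv), DMAP (0.3 equiv), CH2Cl2, 0 °C to rt
Reagents that add atoms: none
Why: Steglich esterification first gives enol ester 22, and DMAP then carries the acyl group from O4 to C3 (Fries-type 1,3 O-to-C acyl shift through an acylpyridinium–enolate ion pair), the chelated β-tricarbonyl enol being the thermodynamic sink, while no stereocentre or alkene is affected.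

Step 12
Reactants: 23 tert-butyl ester of the target
Product: 24 (2E,4S)-2-[(1E,4R)-7-[(6R)-4-hydroxy-6-methyl-2-oxo-5,6-dihydro-2H-pyran-3-yl]-4-methyl-7-oxohept-1-en-1-yl]-4-methylhex-2-enoic acid (CNP0281879.1)
Conditions: CF3CO2H/CH2Cl2 (1:4), 0 °C to rt
Reagents that add atoms: none
Why: Acid-mediated cleavage of the tert-butyl ester by loss of the tert-butyl cation (E1) should free the acid without touching the acylpyranone enol, the electron-poor diene or the three stereocentres.

**Compound list**

1 | 4-methylcyclohexanone | CC1CCC(=O)CC1 | starting material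
2 | Criegee adduct, 1-hydroxy-4-methylcyclohexyl 3-chlorobenzenecarboperoxoate | CC1CCC(O)(OOC(=O)c2cccc(Cl)c2)CC1 | intermediate (not isolated)
3 | (R)-5-methyloxepan-2-one | O=C1CC[C@@H](C)CCO1 | intermediate
4 | methyl (R)-6-hydroxy-4-methylhexanoate | COC(=O)CC[C@@H](C)CCO | intermediate
5 | methyl (R)-4-methyl-6-oxohexanoate | COC(=O)CC[C@@H](C)CC=O | intermediate
6 | 2-(dichloromethyl)-4,4,5,5-tetramethyl-1,3,2-dioxaborolane | ClC(Cl)B1OC(C)(C)C(C)(C)O1 | starting material
7 | gem-dichromium reagent, [(4,4,5,5-tetramethyl-1,3,2-dioxaborolan-2-yl)methanediyl]bis(dichlorochromium), trivalent chromium | CC1(C)OB(OC1(C)C)C([Cr](Cl)Cl)[Cr](Cl)Cl | intermediate (not isolated)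
8 | methyl (4R,6E)-4-methyl-7-(4,4,5,5-tetramethyl-1,3,2-dioxaborolan-2-yl)hept-6-enoate | COC(=O)CC[C@@H](C)C/C=C/B1OC(C)(C)C(C)(C)O1 | intermediate
9 | (S)-2-methylbutan-1-ol | CC[C@H](C)CO | starting material
10 | (S)-2-methylbutanal | CC[C@H](C)C=O | intermediate
11 | tert-butyl (triphenylphosphoranylidene)acetate | CC(C)(C)OC(=O)C=P(c1ccccc1)(c1ccccc1)c1ccccc1 | starting material
12 | bromo ylide, tert-butyl bromo(triphenylphosphoranylidene)acetate | CC(C)(C)OC(=O)C(Br)=P(c1ccccc1)(c1ccccc1)c1ccccc1 | intermediate (not isolated)
13 | tert-butyl (2Z,4S)-2-bromo-4-methylhex-2-enoate | CC[C@H](C)/C=C(\Br)C(=O)OC(C)(C)C | intermediate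
14 | methyl (4R,6E,8E,10S)-8-(tert-butoxycarbonyl)-4,10-dimethyldodeca-6,8-dienoate | CC[C@H](C)/C=C(\C=C\C[C@H](C)CCC(=O)OC)C(=O)OC(C)(C)C | intermediate
15 | (4R,6E,8E,10S)-8-(tert-butoxycarbonyl)-4,10-dimethyldodeca-6,8-dienoic acid | CC[C@H](C)/C=C(\C=C\C[C@H](C)CCC(=O)O)C(=O)OC(C)(C)C | intermediate
16 | methyl (R)-3-hydroxybutanoate | COC(=O)C[C@@H](C)O | starting material
17 | tert-butyl acetate | CC(=O)OC(C)(C)C | starting material
18 | lithium enolate of tert-butyl acetate | C=C(O[Li])OC(C)(C)C | intermediate (not isolated)
19 | tert-butyl (R)-5-hydroxy-3-oxohexanoate | C[C@@H](O)CC(=O)CC(=O)OC(C)(C)C | intermediate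
20 | hydroxy keto acid, (R)-5-hydroxy-3-oxohexanoic acid | C[C@@H](O)CC(=O)CC(=O)O | intermediate (not isolated)
21 | (R)-6-methyldihydro-2H-pyran-2,4(3H)-dione (dione tautomer of the 4-hydroxy-5,6-dihydropyran-2-one) | C[C@@H]1CC(=O)CC(=O)O1 | intermediate
22 | enol ester, (6R)-6-methyl-2-oxo-5,6-dihydro-2H-pyran-4-yl (4R,6E,8E,10S)-8-(tert-butoxycarbonyl)-4,10-dimethyldodeca-6,8-dienoate | CC[C@H](C)/C=C(\C=C\C[C@H](C)CCC(=O)OC1=CC(=O)O[C@H](C)C1)C(=O)OC(C)(C)C | intermediate (not isolated)
23 | tert-butyl (2E,4S)-2-[(1E,4R)-7-[(6R)-4-hydroxy-6-methyl-2-oxo-5,6-dihydro-2H-pyran-3-yl]-4-methyl-7-oxohept-1-en-1-yl]-4-methylhex-2-enoate | CC[C@H](C)/C=C(\C=C\C[C@H](C)CCC(=O)C1=C(O)C[C@@H](C)OC1=O)C(=O)OC(C)(C)C | intermediate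
24 | (2E,4S)-2-[(1E,4R)-7-[(6R)-4-hydroxy-6-methyl-2-oxo-5,6-dihydro-2H-pyran-3-yl]-4-methyl-7-oxohept-1-en-1-yl]-4-methylhex-2-enoic acid (CNP0281879.1) | CC[C@H](C)/C=C(\C=C\C[C@H](C)CCC(=O)C1=C(O)C[C@@H](C)OC1=O)C(=O)O | target

**Step count**

Total: 12 steps. Longest linear sequence: 8 steps (steps 1, 2, 3, 4, 7, 8, 11, 12).

**Steps most likely to fail, with fallbacks**

Step 1. The methyl group is a small handle, so discrimination between the two enantiotopic methylene groups may be weak, or induction may run in the wrong sense with the ligand at hand; either would erode the configuration at C4'. Fallback (resolution in place of desymmetrisation, same ring cleavage), setting out from 1 and returning at 3: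
- Ketone 1 is oxidised without a chiral catalyst (mCPBA, NaHCO3, CH2Cl2) to racemic 5-methyloxepan-2-one F1.
- Immobilised Candida antarctica lipase B with benzyl alcohol (0.6 equiv) in toluene is then expected, by analogy with lipase ring opening of 4-substituted caprolactones, to open the (S)-lactone faster, giving benzyl (S)-6-hydroxy-4-methylhexanoate F2.
- The unreacted (R)-lactone is separated by chromatography and is compound 3.

Step 7. The C–Br carbon of 13 lies between the tert-butyl ester and a cis sec-butyl group, so transmetalation may be slow and protodeboronation of 8 or erosion of alkene geometry may compete. Fallback (the C6'=C7' bond is made by Wittig olefination; steps 4, 6 and 7 are replaced), setting out from aldehydes 10 and 5 and returning at 14: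
- Aldehyde 10 and tert-butyl acrylate (DABCO, rt, Morita–Baylis–Hillman reaction) give tert-butyl (4S)-3-hydroxy-4-methyl-2-methylidenehexanoate F3; its C3 epimers are inconsequential because C3 becomes sp2.
- NBS/Me2S (CH2Cl2, 0 °C) converts it with allylic transposition into tert-butyl (2Z,4S)-2-(bromomethyl)-4-methylhex-2-enoate F4.
- PBu3 in MeCN gives tributyl[(2Z,4S)-2-(tert-butoxycarbonyl)-4-methylhex-2-en-1-yl]phosphonium bromide F5.
- KOtBu (THF, −78 °C) forms the allylic ylide tert-butyl (2Z,4S)-4-methyl-2-[(tributylphosphoranylidene)methyl]hex-2-enoate F6, to which aldehyde 5 is added to give 14; allylic trialkylphosphonium ylides favour E-olefins.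

Step 11. The O-to-C acyl shift may stall at enol ester 22, or the activated acid may be diverted to its N-acylurea, so that C3 is not acylated. Fallback (the pyranone ring is closed after the chain is attached; steps 9 to 11 are replaced), setting out from acid 15 and hydroxy ester 16 and returning at 23:
- Acid 15 is condensed with Meldrum's acid (DCC, DMAP, CH2Cl2, 0 °C) to the acyl Meldrum's acid tert-butyl (2E,4S)-2-[(1E,4R)-7-(2,2-dimethyl-4,6-dioxo-1,3-dioxan-5-ylidene)-7-hydroxy-4-methylhept-1-en-1-yl]-4-methylhex-2-enoate F7.
- Heating with 16 in toluene (80 °C) transfers the β-ketoacyl group to the secondary hydroxyl group with loss of acetone and CO2, giving the β-keto ester 12-tert-butyl 1-[(2R)-4-methoxy-4-oxobutan-2-yl] (6R,8E,10E)-10-[(2S)-butan-2-ylmethylidene]-6-methyl-3-oxododec-8-enedioate, in short the 3-oxo ester of 16 with the chain of 15, F8.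
- Dieckmann cyclisation of the active methylene group onto the methyl ester (KOtBu, tBuOH–THF, 0 °C) closes the ring and gives 23.

Further compounds
F1 | step 1 | racemic 5-methyloxepan-2-one | CC1CCOC(=O)CC1
F2 | step 1 | benzyl (S)-6-hydroxy-4-methylhexanoate | O=C(CC[C@H](C)CCO)OCc1ccccc1
F3 | step 7 | tert-butyl (4S)-3-hydroxy-4-methyl-2-methylidenehexanoate (both C3 epimers) | CC[C@H](C)C(O)C(=C)C(=O)OC(C)(C)C
F4 | step 7 | tert-butyl (2Z,4S)-2-(bromomethyl)-4-methylhex-2-enoate | CC[C@H](C)/C=C(\CBr)C(=O)OC(C)(C)C
F5 | step 7 | tributyl[(2Z,4S)-2-(tert-butoxycarbonyl)-4-methylhex-2-en-1-yl]phosphonium bromide | CC[C@H](C)/C=C(\C[P+](CCCC)(CCCC)CCCC)C(=O)OC(C)(C)C.[Br-]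
F6 | step 7 | tert-butyl (2Z,4S)-4-methyl-2-[(tributylphosphoranylidene)methyl]hex-2-enoate | CC[C@H](C)/C=C(\C=P(CCCC)(CCCC)CCCC)C(=O)OC(C)(C)C
F7 | step 11 | acyl Meldrum's acid of 15 (enol form) | CC[C@H](C)/C=C(\C=C\C[C@H](C)CCC(O)=C1C(=O)OC(C)(C)OC1=O)C(=O)OC(C)(C)C
F8 | step 11 | β-keto ester of 16 with the chain of 15 | CC[C@H](C)/C=C(\C=C\C[C@H](C)CCC(=O)CC(=O)O[C@H](C)CC(=O)OC)C(=O)OC(C)(C)C
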